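The earlier runs and the new flask were computed with made-up constants; noise was put on by code.

5 questions stand on 4 flasks with one charge and different temperatures: which gives most target, and how much target each holds at the end.

all flasks: starting material 0.050 M
- dawn: partner 0.11 M; second substrate 0.050 M; third substrate 0.010 M; temperature −40 °C; run made earlier
- cedar: partner 0.0550 M; second substrate 0.0500 M; third substrate 0.0100 M; temperature −40 °C; time 5.0 min
- birch: partner 0.0550 M; second substrate 0.0500 M; third substrate 0.0100 M; temperature −20 °C; time 5.0 min
- maple: partner 0.0550 M; second substrate 0.0500 M; third substrate 0.0100 M; at −40 °C until 1.5 min, from then on at 0 °C; time 5.0 min
- alder: partner 0.0550 M; second substrate 0.0500 M; third substrate 0.0100 M; temperature 0 °C; time 5.0 min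

dawn run (percent of the starting material charged)

| time / s | target / % | starting material / % |
|---|---|---|
| 20.0 | 14 | 91 |
| 40.0 | 14 | 81 |
| 50.0 | 24 | 79 |
| 80.0 | 33 | 72 |
| 90.0 | 34 | 59 |

(standard deviation of a reading: 2 percentage points)

- percent here means starting material units held: one side product counts as two
- the earlier runs were read with a standard deviation of 2 percentage points
- steps that have been proposed: 2 second substrate -> homo dimer; second substrate + partner -> second product; starting material + target -> side product; starting material + partner -> target; third substrate + partner -> third product
- the earlier runs do not show what temperature does; that part of a forecast is a guess

1. the flask that comes out highest in amount of target, in percent of the starting material charged, or "all alike" when all lie within 1.5 percentage points (cedar / birch / maple / alder / all alike)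
2. target at the end, in percent of the starting material charged, cedar
3. target at the end, in percent of the starting material charged, birch
4. target at the end, in percent of the starting material charged, maple
5. target at the end, in percent of the starting material charged, alder

Treating partner as constant (pseudo-first-order), the integrated rate and the last dawn reading give a rate constant, itself a reading with scatter, for starting material + partner at −40 °C:

k = −ln(fraction of starting material left) / (time × [partner]) = 0.0533 /M/s

A flask's clock is then 1/(k[partner]). The dawn run is silent on temperature, so this reckoning borrows the forecast's guess of a factor 6 per 20.0 K. From fastest to slowest:

alder: 9.48 s
birch: 56.9 s
dawn: 171 s
cedar: 341 s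

Alder's clock is far shorter than the 5.0 min allowed, and birch's is shorter too, so both should approach their end state. Maple warms after 1.5 min, before one cedar clock has passed, and should then run on alder's clock. Cedar's clock exceeds the time allowed, so cedar should stay unfinished.

The end state is a matter of balance. Partner less third substrate is 0.0450 M, less than the starting material charged, so partner is the limiting reagent here, whereas dawn had 0.100 M. Surplus starting material can then react with target, and each such turn removes one of each. Counting every partner that reaches starting material gives:

target = margin − 2[second product]/[starting material charged] − 2[partner left]/[starting material charged] + [starting material left]/[starting material charged]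

Here 80.0% is the partner margin: twice the partner remaining after third substrate, per starting material charged, less one, which is the target of a flask holding no starting material, no partner and no second product. The dawn run carries no reading of second product, so this reckoning commits to the margin and to the sign of the last term: at equal second product and partner left, a flask with starting material left holds more target than one without.

The forecast chose maple, with 33% for cedar, 58% for birch, 62% for maple and 60% for alder: “Alder and maple finish, limited by partner sharing and side product.”

The flasks gave 33.1% in cedar, 40.0% in birch, 31.4% in maple and 28.4% in alder, so birch came highest.

2 second substrate → homo dimer (k = 2.40 /M/s, Ea = 38.0 kJ/mol); second substrate + partner → second product (k = 0.740 /M/s, Ea = 41.0 kJ/mol); starting material + target → side product (k = 0.100 /M/s, Ea = 50.0 kJ/mol); starting material + partner → target (k = 0.370 /M/s, Ea = 45.0 kJ/mol); third substrate + partner → third product (k = 12.0 /M/s, Ea = 40.0 kJ/mol); (constants at −20 °C) In birch, second product was half made by 0.113 min, and target was being made 5.29 times faster than used at 0.566 min, but by 5.00 min the ratio of made to used had fallen to 0.557. At 5.00 min, with second product at 0.0119 M, 5.5% of the partner charge and 20% of the starting material charge left, the margin of 80.0% gives birch 40.0%; with second product at 0.0124 M, 1.5% of the partner charge and 1.3% of the starting material charge left, it gives alder 28.4%.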